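Marchantin G is cut at the diaryl ether bond between the oxygen of the para-phenylene ring A and C3 of the ketone-bearing catechol ring B; that carbon lies ortho to the C4 hydroxyl, which is para to the acyl carbon, the pattern an oxidative phenol coupling leaves behind. One electrochemical operation (anodic oxidation, then zinc) should join the ring A phenol oxygen to an iodinated ortho carbon of the ring B phenol and close the 18-membered macrocycle. Its precursor is an open-chain tetra-aryl compound: ring A as a 2,6-dichlorophenol, ring B as a 2,6-diiodophenol with the ketone masked as a dioxolane, ring C the meta-phenylene on the ketone methylene, ring D a methyl-protected phenol.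

Key step: step 9

Remark: the ring A phenol is carried free from step 3 on, since its two ortho chlorines make it a weak nucleophile and leave no position open to iodination; 1-(allyloxy)-4-bromobenzene and 4-bromo-2,6-dichlorophenol are taken as catalogue compounds.

Step 1
Reactants: 1 methyl 2-(3-hydroxyphenyl)acetate; 2 2-fluoro-3-methoxybenzaldehyde
Product: 3 methyl 2-[3-(2-formyl-6-methoxyphenoxy)phenyl]acetate
Conditions: K2CO3, DMF, 110 °C
Reagents that add atoms: none
Why: Nucleophilic aromatic substitution, in which the ortho formyl group activates the C–F carbon towards the phenoxide of 1 and fluoride leaves from the addition intermediate.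

Step 2
Reactants: 3 methyl 2-[3-(2-formyl-6-methoxyphenoxy)phenyl]acetate
Product: 4 methyl 2-[3-(2-ethenyl-6-methoxyphenoxy)phenyl]acetate
Conditions: Ph3PCH3Br, KOtBu, THF, 0 °C → rt
Reagents that add atoms: methyltriphenylphosphonium bromide, C[P+](c1ccccc1)(c1ccccc1)c1ccccc1.[Br-]
Why: Wittig methylenation, since the non-stabilised ylide should add to the aldehyde far faster than to the ester.

Step 3
Reactants: 4 methyl 2-[3-(2-ethenyl-6-methoxyphenoxy)phenyl]acetate; 5 4-bromo-2,6-dichlorophenol
Product: 7 methyl 2-[3-[2-[2-(3,5-dichloro-4-hydroxyphenyl)ethyl]-6-methoxyphenoxy]phenyl]acetate, via B-alkyl-9-BBN adduct 6 (not isolated)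
Conditions: 9-BBN, THF, 0 °C → rt; then 5, PdCl2(dppf) (5 mol %), aq. K3PO4, THF/DMF, 60 °C
Reagents that add atoms: none
Why: Anti-Markovnikov hydroboration of the styrene followed by B-alkyl Suzuki–Miyaura coupling, in which zerovalent palladium should insert into the C–Br bond and not into the two hindered C–Cl bonds, gives the saturated two-carbon bridge without any alkene reduction.

Step 4
Reactants: 7 methyl 2-[3-[2-[2-(3,5-dichloro-4-hydroxyphenyl)ethyl]-6-methoxyphenoxy]phenyl]acetate
Product: 8 2-[3-[2-[2-(3,5-dichloro-4-hydroxyphenyl)ethyl]-6-methoxyphenoxy]phenyl]-N-methoxy-N-methylacetamide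
Conditions: MeNH(OMe)·HCl, iPrMgCl, THF, −20 → 0 °C; aq. NH4Cl
Reagents that add atoms: N,O-dimethylhydroxylamine hydrochloride, CNOC.Cl
Why: Weinreb amide formation by aminolysis of the methyl ester with the magnesium amide made in the flask, the acidic phenol being carried as its magnesium salt.

Step 5
Reactants: 8 2-[3-[2-[2-(3,5-dichloro-4-hydroxyphenyl)ethyl]-6-methoxyphenoxy]phenyl]-N-methoxy-N-methylacetamide; 9 1-(allyloxy)-4-bromobenzene
Product: 11 1-[4-(allyloxy)phenyl]-2-[3-[2-[2-(3,5-dichloro-4-hydroxyphenyl)ethyl]-6-methoxyphenoxy]phenyl]ethan-1-one, via 4-(allyloxy)phenylmagnesium bromide 10 (not isolated)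
Conditions: 9, Mg, THF, rt → 40 °C; then 8 (2.5 equiv of 10), THF, −20 → 0 °C; 1 M HCl
Reagents that add atoms: none
Why: Grignard addition to a Weinreb amide, which stops at the chelated tetrahedral adduct and releases the aryl benzyl ketone only on work-up; one equivalent of 10 is spent on the phenolic proton.

Step 6
Reactants: 11 1-[4-(allyloxy)phenyl]-2-[3-[2-[2-(3,5-dichloro-4-hydroxyphenyl)ethyl]-6-methoxyphenoxy]phenyl]ethan-1-one
Product: 12 4-[2-[2-[3-[[2-[4-(allyloxy)phenyl]-1,3-dioxolan-2-yl]methyl]phenoxy]-3-methoxyphenyl]ethyl]-2,6-dichlorophenol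
Conditions: HOCH2CH2OH, TsOH·H2O (cat.), toluene, reflux, Dean–Stark
Reagents that add atoms: ethylene glycol, OCCO
Why: Acid-catalysed ketalisation driven by azeotropic removal of water, done while the ring B oxygen is still an ether so that the carbonyl is not deactivated by a free para hydroxyl.

Step 7
Reactants: 12 4-[2-[2-[3-[[2-[4-(allyloxy)phenyl]-1,3-dioxolan-2-yl]methyl]phenoxy]-3-methoxyphenyl]ethyl]-2,6-dichlorophenol
Product: 13 2,6-dichloro-4-[2-[2-[3-[[2-(4-hydroxyphenyl)-1,3-dioxolan-2-yl]methyl]phenoxy]-3-methoxyphenyl]ethyl]phenol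
Conditions: Pd(PPh3)4 (5 mol %), morpholine, THF, rt
Reagents that add atoms: none
Why: Tsuji–Trost deallylation, in which zerovalent palladium ionises the aryl allyl ether and morpholine traps the allyl unit, under non-acidic conditions that should spare the ketal and the aryl chlorides.

Step 8
Reactants: 13 2,6-dichloro-4-[2-[2-[3-[[2-(4-hydroxyphenyl)-1,3-dioxolan-2-yl]methyl]phenoxy]-3-methoxyphenyl]ethyl]phenol
Product: 14 seco dichlorophenol diiodophenol ketal, 4-[2-[[3-[2-[2-(3,5-dichloro-4-hydroxyphenyl)ethyl]-6-methoxyphenoxy]phenyl]methyl]-1,3-dioxolan-2-yl]-2,6-diiodophenol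
Conditions: I2 (2.2 equiv), morpholine, CH2Cl2/MeOH, 0 °C → rt
Reagents that add atoms: iodine, [I][I]
Why: Electrophilic aromatic iodination by the iodine–morpholine complex should take place only at the two free ortho positions of the ring B phenol, because ring A has no open ortho or para position and the basic medium protects the ketal.

Step 9
Reactants: 14 seco dichlorophenol diiodophenol ketal
Product: 16 macrocyclic dichloro iodo phenol ketal, via macrocyclic aryloxy diiodo dienone 15 (not isolated)
Conditions: constant current, glassy-carbon anode/Pt cathode, undivided cell, 0.1 M LiClO4, MeOH, 1 mM, ca. 2.2 F/mol, rt; then Zn dust, AcOH/NaOAc, 0 °C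
Reagents that add atoms: none
Why: Two-electron anodic oxidation of the ring B 2,6-diiodophenol should give a phenoxonium ion whose iodine-bearing ortho carbon is captured by the ring A phenol oxygen to give the 6-aryloxy-2,6-diiodocyclohexa-2,4-dienone 15, and zinc then cleaves the C–I bond at the sp3 carbon so that ring B rearomatises to the 2-aryloxy-6-iodophenol. The closest known reaction type is the anodic (or Tl(NO3)3) oxidative coupling of ortho,ortho'-dihalophenols to ortho-hydroxy diaryl ethers with zinc work-up, which has also been used to close macrocyclic diaryl ethers. The 18-membered ring is closed end to end by intramolecular C–O bond formation, oxygen of ring A onto a cationic carbon of ring B, and high dilution with low current density should hold back oligomers. The only new stereocentre is the transient sp3 carbon of 15, formed racemic and erased by the reduction, so no control element is needed. Chemoselectivity (ring B oxidised, ring A the nucleophile) rests on iodine against chlorine substitution, regioselectivity is no issue because the two ortho carbons of ring B are equivalent, the ortho halogens block C–C coupling, the fully substituted ketal carbon para to the hydroxyl excludes a quinone methide, and methanol adducts at that para carbon should be returned to the phenol by zinc.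

Step 10
Reactants: 16 macrocyclic dichloro iodo phenol ketal
Product: 17 macrocyclic dichloro catechol ketal
Conditions: CuI (10 mol %), 8-hydroxyquinoline (20 mol %), NaOH, DMSO/H2O, 100 °C, Ar; then pH 6 phosphate buffer
Reagents that add atoms: sodium hydroxide, [Na+].[OH-]
Why: Copper-catalysed hydroxylation of an aryl iodide (Ullmann-type C–O coupling with hydroxide), long used to turn ortho-iodophenols into catechols, should act at C–I only, since the hindered aryl chlorides react far more slowly and the ketal is stable to base.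

Step 11
Reactants: 17 macrocyclic dichloro catechol ketal
Product: 18 macrocyclic catechol ketal
Conditions: H2 (1 atm), 10% Pd/C, Et3N, MeOH/THF, rt
Reagents that add atoms: none
Why: Palladium-catalysed hydrodechlorination with an amine as HCl acceptor should remove both aryl chlorides, while the ketal keeps the benzylic carbonyl carbon safe from reduction.

Step 12
Reactants: 18 macrocyclic catechol ketal
Product: 19 marchantin G
Conditions: BBr3, CH2Cl2, −78 → 0 °C; then 1 M HCl, THF, rt
Reagents that add atoms: water, O
Why: Lewis-acid cleavage of the aryl methyl ether by BBr3 frees the ring D phenol, and the aqueous acid work-up completes hydrolysis of the dioxolane to the aryl ketone, whose oxygen then comes from water.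

Compound list
1 | methyl 2-(3-hydroxyphenyl)acetate | COC(=O)Cc1cccc(O)c1 | starting material
2 | 2-fluoro-3-methoxybenzaldehyde | O=Cc1cccc(OC)c1F | starting material
3 | methyl 2-[3-(2-formyl-6-methoxyphenoxy)phenyl]acetate | COC(=O)Cc1cccc(Oc2c(C=O)cccc2OC)c1 | intermediate
4 | methyl 2-[3-(2-ethenyl-6-methoxyphenoxy)phenyl]acetate | COC(=O)Cc1cccc(Oc2c(C=C)cccc2OC)c1 | intermediate
5 | 4-bromo-2,6-dichlorophenol | Oc1c(Cl)cc(Br)cc1Cl | starting material
6 | B-alkyl-9-BBN adduct, methyl 2-[3-[2-[2-(9-borabicyclo[3.3.1]nonan-9-yl)ethyl]-6-methoxyphenoxy]phenyl]acetate (formed in the flask, not isolated) | COC(=O)Cc1cccc(Oc2c(CCB3C4CCCC3CCC4)cccc2OC)c1 | intermediate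
7 | methyl 2-[3-[2-[2-(3,5-dichloro-4-hydroxyphenyl)ethyl]-6-methoxyphenoxy]phenyl]acetate | COC(=O)Cc1cccc(Oc2c(CCc3cc(Cl)c(O)c(Cl)c3)cccc2OC)c1 | intermediate
8 | 2-[3-[2-[2-(3,5-dichloro-4-hydroxyphenyl)ethyl]-6-methoxyphenoxy]phenyl]-N-methoxy-N-methylacetamide | CON(C)C(=O)Cc1cccc(Oc2c(CCc3cc(Cl)c(O)c(Cl)c3)cccc2OC)c1 | intermediate
9 | 1-(allyloxy)-4-bromobenzene | C=CCOc1ccc(Br)cc1 | starting material
10 | 4-(allyloxy)phenylmagnesium bromide (formed in the flask, not isolated) | C=CCOc1ccc([Mg]Br)cc1 | intermediate
11 | 1-[4-(allyloxy)phenyl]-2-[3-[2-[2-(3,5-dichloro-4-hydroxyphenyl)ethyl]-6-methoxyphenoxy]phenyl]ethan-1-one | C=CCOc1ccc(cc1)C(=O)Cc1cccc(Oc2c(CCc3cc(Cl)c(O)c(Cl)c3)cccc2OC)c1 | intermediate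
12 | ethylene ketal of 11, 4-[2-[2-[3-[[2-[4-(allyloxy)phenyl]-1,3-dioxolan-2-yl]methyl]phenoxy]-3-methoxyphenyl]ethyl]-2,6-dichlorophenol | C=CCOc1ccc(cc1)C1(Cc2cccc(Oc3c(CCc4cc(Cl)c(O)c(Cl)c4)cccc3OC)c2)OCCO1 | intermediate
13 | 2,6-dichloro-4-[2-[2-[3-[[2-(4-hydroxyphenyl)-1,3-dioxolan-2-yl]methyl]phenoxy]-3-methoxyphenyl]ethyl]phenol | Oc1ccc(cc1)C1(Cc2cccc(Oc3c(CCc4cc(Cl)c(O)c(Cl)c4)cccc3OC)c2)OCCO1 | intermediate
14 | seco dichlorophenol diiodophenol ketal, 4-[2-[[3-[2-[2-(3,5-dichloro-4-hydroxyphenyl)ethyl]-6-methoxyphenoxy]phenyl]methyl]-1,3-dioxolan-2-yl]-2,6-diiodophenol | Oc1c(Cl)cc(CCc2cccc(OC)c2Oc2cccc(CC3(OCCO3)c3cc(I)c(O)c(I)c3)c2)cc1Cl | intermediate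
15 | macrocyclic aryloxy diiodo dienone: ring B as a 2,6-diiodocyclohexa-2,4-dienone whose sp3 C6 carries iodine and the ring A oxygen, racemic at that carbon (formed in the flask, not isolated) | O1CCOC12Cc3cccc(c3)Oc3c(OC)cccc3CCc3cc(Cl)c(c(Cl)c3)OC3(I)C=C2C=C(I)C3=O | intermediate
16 | macrocyclic dichloro iodo phenol ketal: 18-membered ring, ring A 2,6-dichloro-1,4-phenylene ether, ring B 3-aryloxy-4-hydroxy-5-iodophenyl on the dioxolane carbon, ring D methyl ether | O1CCOC12Cc3cccc(c3)Oc3c(OC)cccc3CCc3cc(Cl)c(c(Cl)c3)Oc3cc2cc(I)c3O | intermediate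
17 | macrocyclic dichloro catechol ketal: as 16 with hydroxyl in place of iodine | O1CCOC12Cc3cccc(c3)Oc3c(OC)cccc3CCc3cc(Cl)c(c(Cl)c3)Oc3cc2cc(O)c3O | intermediate
18 | macrocyclic catechol ketal: as 17 without the two chlorines | O1CCOC12Cc3cccc(c3)Oc3c(OC)cccc3CCc3ccc(cc3)Oc3cc2cc(O)c3O | intermediate
19 | marchantin G (achiral) | O=C1Cc2cccc(c2)Oc2c(O)cccc2CCc2ccc(cc2)Oc2cc1cc(O)c2O | target

Total step count: 12. Longest linear sequence: 12 steps (1 → 19); compounds 2, 5 and 9 enter as purchased materials.

Steps most likely to fail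

Step 9. The ring closure may lose to intermolecular coupling. The oxidised ring B may be trapped by methanol at the ketal-bearing para carbon and then shed that carbon. Ring A may be oxidised as well if the potential gap proves too narrow. The fallback gives up the oxidative coupling and forms the same O–C3 bond by copper-mediated substitution. It sets out from 7 and returns at 19. Hydrodechlorination of 7 (H2, Pd/C, Et3N, MeOH) would give the chlorine-free phenol ester F1. Crossed Claisen condensation of its enolate (LiN(SiMe3)2, THF, −78 °C → rt) with purchased methyl 3-bromo-4,5-dimethoxybenzoate would give the racemic β-keto ester F2. Krapcho dealkoxycarbonylation (LiCl, wet DMSO, 140 °C) would give the bromo ketone F3, and ketalisation (ethylene glycol, TsOH, toluene, Dean–Stark) the seco bromide ketal F4. An intramolecular Ullmann diaryl ether synthesis (CuI, N,N-dimethylglycine, Cs2CO3, dioxane, 100 °C, slow addition) would close the 18-membered ring to the macrocyclic trimethyl ether ketal F5. BBr3 followed by aqueous acid would then cleave the three methyl ethers and the ketal to give 19.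

Step 10. Reductive loss of iodine may compete with hydroxylation, and the catechol may be oxidised by air under the hot basic conditions. The fallback brings in the oxygen by electrophilic oxidation of the phenol instead of substitution of the iodide. It sets out from 16 and returns at 18. Hydrogenolysis (H2, Pd/C, Et3N, MeOH/THF) would remove the iodine and both chlorines to give the halogen-free monophenol ketal F6. IBX (DMF, rt) would oxidise its only free ortho position, C5 of ring B, to the ortho-quinone ketal F7. Na2S2O4 (aq. THF) would reduce this to catechol 18.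

Step 3. Oxidative addition into the electron-rich bromophenoxide may be slow, so that the alkylborane is lost by protodeboronation or β-hydride elimination before it couples. The fallback builds the bridge through an alkene. It sets out from 4 and 5 and returns at 7. A Heck reaction (Pd(OAc)2, P(o-tolyl)3, Et3N, DMF, 100 °C) would give the (E)-stilbene F8. Diimide reduction (TsNHNH2, NaOAc, THF/H2O, reflux) would then saturate the alkene without touching the C–Cl bonds to give 7.

Further compounds
F1 | step 9 | chlorine-free phenol ester, methyl 2-[3-[2-[2-(4-hydroxyphenyl)ethyl]-6-methoxyphenoxy]phenyl]acetate | COC(=O)Cc1cccc(Oc2c(CCc3ccc(O)cc3)cccc2OC)c1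
F2 | step 9 | β-keto ester, methyl 3-(3-bromo-4,5-dimethoxyphenyl)-2-[3-[2-[2-(4-hydroxyphenyl)ethyl]-6-methoxyphenoxy]phenyl]-3-oxopropanoate (racemic) | COC(=O)C(C(=O)c1cc(Br)c(OC)c(OC)c1)c1cccc(Oc2c(CCc3ccc(O)cc3)cccc2OC)c1
F3 | step 9 | bromo ketone, 1-(3-bromo-4,5-dimethoxyphenyl)-2-[3-[2-[2-(4-hydroxyphenyl)ethyl]-6-methoxyphenoxy]phenyl]ethan-1-one | O=C(Cc1cccc(Oc2c(CCc3ccc(O)cc3)cccc2OC)c1)c1cc(Br)c(OC)c(OC)c1
F4 | step 9 | seco bromide ketal, 4-[2-[2-[3-[[2-(3-bromo-4,5-dimethoxyphenyl)-1,3-dioxolan-2-yl]methyl]phenoxy]-3-methoxyphenyl]ethyl]phenol | Oc1ccc(CCc2cccc(OC)c2Oc2cccc(CC3(OCCO3)c3cc(Br)c(OC)c(OC)c3)c2)cc1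
F5 | step 9 | macrocyclic trimethyl ether ketal (ring B 4,5-dimethoxy, ring D methoxy, dioxolane in place of the ketone) | O1CCOC12Cc3cccc(c3)Oc3c(OC)cccc3CCc3ccc(cc3)Oc3cc2cc(OC)c3OC
F6 | step 10 | halogen-free monophenol ketal (ring B 3-aryloxy-4-hydroxyphenyl) | O1CCOC12Cc3cccc(c3)Oc3c(OC)cccc3CCc3ccc(cc3)Oc3cc2ccc3O
F7 | step 10 | ortho-quinone ketal (ring B as 3-aryloxy-1,2-benzoquinone) | O1CCOC12Cc3cccc(c3)Oc3c(OC)cccc3CCc3ccc(cc3)OC3=CC2=CC(=O)C3=O
F8 | step 3 | (E)-stilbene, methyl 2-[3-[2-[(E)-2-(3,5-dichloro-4-hydroxyphenyl)ethenyl]-6-methoxyphenoxy]phenyl]acetate | COC(=O)Cc1cccc(Oc2c(/C=C/c3cc(Cl)c(O)c(Cl)c3)cccc2OC)c1
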